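Step two cannot run at the start of these flasks: it needs D, and the charge holds none.

the same everywhere: G 0.10 M; X 0.0950 M; time 20 h
- Friday's: temperature 50 °C
- Thursday's: temperature 65 °C
- Sunday's: temperature 80 °C
- Monday's: temperature 35 °C

- the flask that comes out highest in amount of Z, in percent of the G charged, or "all alike" when all lie within 1.5 percentage points (Friday's / Thursday's / Sunday's / Monday's / all alike)
- Z at the end, in percent of the G charged, Friday's
- Z at the end, in percent of the G charged, Thursday's
- Z at the end, in percent of the G charged, Sunday's
- Z at the end, in percent of the G charged, Monday's

- percentages count the G that a species holds: one Q.Z counts as two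
- solid, in amounts per volume of the solution: G
- all constants are for 35 °C and move with temperature by the activation energies
- at the start none of G is in solution
- what has only dissolved of G counts as not reacted

    Q + X → Z + D (k1 = 4.98 × 10⁻⁵ /M/min, Ea1 = 86.0 kJ/mol)
    Q + X + D → Z + 2 D (k2 = 2.71 /M²/min, Ea2 = 57.0 kJ/mol)
    Q + Z → Q.Z (k3 = 0.180 /M/min, Ea3 = 76.0 kJ/mol)
    G ⇌ Q, rate k4*(cs4 - [Q]) while solid is left; crystals form when [Q] > cs4 (cs4 = 15 mM, k4 = 0.0467 /min)
    (constants at 35 °C)

The following reckoning is my own, for Monday's flask, the coldest, whose constants stand as given.

In the first instants, G dissolves with a time constant of 21.4 min. The charge of 0.10 M is more than the solubility, so Q climbs to 15 mM and stays near it while solid lasts.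

In the middle of Monday's run, X stays close to its charge, and step two becomes pseudo-first-order in D. Its growth constant is a product of three given numbers:

growth constant = step-two constant × solubility of Q × charge of X = 0.00386 /min

The doubling time follows from it:

doubling time = ln(2) / growth constant = 2.99 h

The quantity to carry is this doubling time of D with Q held at its solubility. The time constant of the filling is shorter than the doubling time, so the reckoning drops the filling. The first step feeds this growth. Its rate divided by the growth constant gives a seed of D, the ratio of the first two constants, 0.0184 mM. Step three removes Z at 0.00270 /min per unit of Z, so during exponential growth Z keeps a fixed share of the D made: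

share = growth constant / (growth constant + loss constant) = 58.9 %

D at the end = seed × exp(growth constant × time) = 1.89 mM

Z at the end = 1.11 % of the G charged

At the end of Monday's run the exponential is still short of the charge of G, which it reaches after 37.1 h, longer than the run.

In Sunday's flask, step two is 17 times faster than in Monday's, which brings the doubling time to 10.6 min. The growth constant in Sunday's flask is larger than the dissolution coefficient, which carries no activation energy, so Q is not taken as held there and this reckoning stops. Step three speeds up 44 times over the same span, more than step two, which points to a smaller share of Z in the hot flasks.

The forecast names Friday's, with 20.5 % (18 % to 23 %) there, 16 % (14 % to 18 %) for Thursday's, 12.3 % (10.5 % to 14 %) for Sunday's and 1 % (0.7 % to 1.4 %) for Monday's, where my reckoning gives 1.11 %. Its ground among the warmer flasks is that “hotter flasks lose more Z to Q.Z”.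

The simulation puts Friday's highest, with 20.6 %, then 15.9 % for Thursday's, 12.4 % for Sunday's and 0.991 % for Monday's.

Monday's flask reads D 0.00167 M against the reckoned 1.89 mM. Read at 30 h, the same flask should hold, by the same doubling time of 2.99 h, D of 19.2 mM and Z of 11.3 %. It reads D 0.0137 M and Z 7.73 %, with Q at 13.8 % of the G charged and X at 85.6 % of its own charge. Those readings put the growth constant at 0.00303 /min, lower than the reckoned 0.00386 /min.

All constants were drawn at random within sensible limits; the run is a simulation.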